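**Strategy.** The flavone is disconnected at the O1–C8a bond of ring C. The feature exploited is that C8a of ring A is the single hydrogen-bearing carbon ortho to the acyl-bearing C4a and sits para to the C6 methoxy group, so a 2,3,4-trimethoxyphenyl ketone already holds every ring A oxygen except O1. One anodic dehydrogenative C–H/O–H coupling of the open-chain 1,3-diketone 5, 1-(2,3,4-trimethoxyphenyl)-3-(3-acetoxy-4,5-dimethoxyphenyl)propane-1,3-dione, joins the C2 oxygen to C8a and closes the pyranone ring. The acetate on O3' makes ring B the poorer electron donor. The diketone is assembled from two purchased aromatics by soft-enolisation C-acylation, and methanolysis of the acetate ends the route.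

Key step: step 4

Remarks on the chemistry (assumptions):
- Atom mapping was checked and needs no correction. Aryl C2, C3, C4 (OMe) of the ketone become C5, C6, C7 of the flavone, the aryl C6–H becomes C8a, and the 3-acetoxy-4,5-dimethoxyphenyl ring becomes ring B (C3', C4', C5').
- In the hydrogen-bonded cis-enol of 5 the C2 oxygen faces the C4 oxygen, not C8a. Ring closure therefore needs the rotamer about C3–C4 with this chelate opened, and HFIP is chosen partly because its strong hydrogen-bond donation should open it.
- The O3' acetate is kept as the ring B spectator group. It weakens ring B as a donor, should survive oxalyl chloride, amine/magnesium enolisation and HFIP electrolysis, and comes off without the strong base that would endanger the γ-pyrone.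
- Compounds 1 and 4 are assumed to be purchasable.

Step 1
Reactants: 1 3-hydroxy-4,5-dimethoxybenzoic acid
Product: 2 3-acetoxy-4,5-dimethoxybenzoic acid
Conditions: Ac2O (2 equiv), pyridine, 0 °C to rt; then H2O, rt; dilute HCl work-up
Reagents that add atoms: acetic anhydride, CC(=O)OC(C)=O
Why: Pyridine-promoted O-acetylation of the phenol is fast, the water treatment hydrolyses excess anhydride and any mixed anhydride at the carboxyl group, and the acetyl group is chosen because it weakens ring B as an electron donor yet leaves later under mild methanolysis.

Step 2
Reactants: 2 3-acetoxy-4,5-dimethoxybenzoic acid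
Product: 3 3-acetoxy-4,5-dimethoxybenzoyl chloride (used crude after evaporation)
Conditions: (COCl)2 (1.3 equiv), DMF (cat.), CH2Cl2, 0 °C to rt; evaporate
Reagents that add atoms: oxalyl chloride, O=C(Cl)C(Cl)=O
Why: Chloroiminium (Vilsmeier-type) activation by oxalyl chloride and catalytic DMF converts the acid into the acid chloride under non-nucleophilic conditions that should leave the aryl acetate and the methyl ethers untouched.

Step 3
Reactants: 3 3-acetoxy-4,5-dimethoxybenzoyl chloride (1.2 equiv); 4 2',3',4'-trimethoxyacetophenone
Product: 5 1-(2,3,4-trimethoxyphenyl)-3-(3-acetoxy-4,5-dimethoxyphenyl)propane-1,3-dione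
Conditions: MgBr2·OEt2 (2.5 equiv), i-Pr2NEt (3 equiv), CH2Cl2, 0 °C to rt; then 1 M HCl
Reagents that add atoms: none
Why: Soft enolisation, in which MgBr2 coordination acidifies the methyl ketone enough for the hindered amine to form the magnesium enolate, is followed by crossed Claisen-type C-acylation with 3, and the product is held as an unreactive magnesium diketonate so that a second acylation and attack on the aryl acetate should be avoided.

Step 4
Reactants: 5 1-(2,3,4-trimethoxyphenyl)-3-(3-acetoxy-4,5-dimethoxyphenyl)propane-1,3-dione
Product: 6 5-(5,6,7-trimethoxy-4-oxo-4H-chromen-2-yl)-2,3-dimethoxyphenyl acetate (3'-acetoxy-4',5,5',6,7-pentamethoxyflavone)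
Conditions: undivided cell, graphite anode, Pt cathode, n-Bu4NPF6 (0.1 M), HFIP, constant current 5 mA/cm2, 2.1 F/mol, rt
Reagents that add atoms: none
Why: Proposed new method: the anode should take one electron from the trimethoxylated ring A, the most electron-rich π system of 5; HFIP loosens the internal O–H···O chelate, so the rotamer about C3–C4 that places the C2 oxygen above C8a is populated and this oxygen traps the arene radical cation through a six-membered transition state, after which a second electron transfer gives a cation stabilised by the para C6 methoxy group and loss of the C8a proton restores aromaticity, the two protons leaving as H2 at the cathode. The closest known reaction types are the anodic dehydrogenative lactonisation of biaryl-2-carboxylic acids and anodic C–H/O–H cyclisations of electron-rich arenes in fluorinated alcohols. Ring C closes by attack of oxygen on the sp2 carbon C8a in a six-membered mode, 6-exo-trig if the C8–C8a π bond is counted as the acceptor. No stereocentre is formed. The step needs ring A and not ring B to be attacked and must stop before the richer product ring is oxidised: three methoxy donors on ring A against two donors and a σ-withdrawing acetate on ring B bias the hole to ring A, only the C–H carbon C8a (not the methoxy-bearing ortho carbon) can rearomatise by proton loss, the γ-pyrone carbonyl of the product is hydrogen-bonded or protonated near the anode and so harder to oxidise, and the charge is limited to about 2.1 F/mol.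

Step 5
Reactants: 6 5-(5,6,7-trimethoxy-4-oxo-4H-chromen-2-yl)-2,3-dimethoxyphenyl acetate
Product: 7 2-(3-hydroxy-4,5-dimethoxyphenyl)-5,6,7-trimethoxy-4H-chromen-4-one (3'-hydroxy-4',5,5',6,7-pentamethoxyflavone, the target)
Conditions: K2CO3 (0.3 equiv), MeOH, 0 °C to rt; then aq NH4Cl
Reagents that add atoms: none
Why: Base-catalysed transesterification of the aryl acetate (Zemplén-type methanolysis) expels the good phenoxide leaving group at room temperature, conditions under which the aryl methyl ethers and the γ-pyrone should stay intact.

**Compound list**

1 | 3-hydroxy-4,5-dimethoxybenzoic acid | COc1cc(C(=O)O)cc(O)c1OC | starting material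
2 | 3-acetoxy-4,5-dimethoxybenzoic acid | COc1cc(C(=O)O)cc(OC(C)=O)c1OC | intermediate
3 | 3-acetoxy-4,5-dimethoxybenzoyl chloride | COc1cc(C(=O)Cl)cc(OC(C)=O)c1OC | intermediate
4 | 2',3',4'-trimethoxyacetophenone | CC(=O)c1ccc(OC)c(OC)c1OC | starting material
5 | 1-(2,3,4-trimethoxyphenyl)-3-(3-acetoxy-4,5-dimethoxyphenyl)propane-1,3-dione | COc1ccc(C(=O)CC(=O)c2cc(OC)c(OC)c(OC(C)=O)c2)c(OC)c1OC | intermediate
6 | 5-(5,6,7-trimethoxy-4-oxo-4H-chromen-2-yl)-2,3-dimethoxyphenyl acetate | COc1cc(-c2cc(=O)c3c(OC)c(OC)c(OC)cc3o2)cc(OC(C)=O)c1OC | intermediate
7 | 2-(3-hydroxy-4,5-dimethoxyphenyl)-5,6,7-trimethoxy-4H-chromen-4-one | COc1cc(-c2cc(=O)c3c(OC)c(OC)c(OC)cc3o2)cc(O)c1OC | target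

Total step count: 5. Longest linear sequence: 5 steps (1 → 2 → 3 → 5 → 6 → 7); ketone 4 enters at step 3.

**Steps most likely to fail**

Step 4 (proposed method). The electrolysis may stall at low conversion, oxidise the newly formed tetra-oxygenated ring A further, close onto ring B instead, or couple two enol-derived radicals at C3. The fallback uses known chemistry and sets out from acid chloride 3; the O1 oxygen is bought instead of made. 6'-Hydroxy-2',3',4'-trimethoxyacetophenone F1 (purchased) is converted with LiN(SiMe3)2 (3.2 equiv, THF, −78 °C) into its phenoxide–enolate dianion and acylated with 3 in a one-pot variant of the Baker–Venkataraman sequence. A cold acidic quench should give 1-(6-hydroxy-2,3,4-trimethoxyphenyl)-3-(3-acetoxy-4,5-dimethoxyphenyl)propane-1,3-dione F2. Acid-catalysed cyclodehydration (cat. H2SO4, AcOH, 90 °C) should then deliver flavone acetate 6, where the route is rejoined before step 5.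

Step 3. O-acylation of the magnesium enolate, a second acylation of the product, or acetyl transfer from the aryl acetate to the enolate may erode the C-acylation. The fallback sets out from acid 1 and installs the acetate only after the carbon–carbon bond is made. Fischer esterification (MeOH, cat. H2SO4, reflux) gives methyl 3-hydroxy-4,5-dimethoxybenzoate F3. Crossed Claisen condensation of F3 with ketone 4 (NaH, 3.5 equiv, THF, reflux, the phenol carried as its sodium phenoxide) should give 1-(2,3,4-trimethoxyphenyl)-3-(3-hydroxy-4,5-dimethoxyphenyl)propane-1,3-dione F4. Selective O-acetylation of the phenol (Ac2O 1.1 equiv, pyridine, 0 °C), which should leave the chelated enol alone as in phenolic 1,3-diketones of the curcumin type, returns to the route at 5.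

Step 5. Methoxide may add to C2 of the γ-pyrone and open ring C, or the cleavage may stall once the product phenoxide buffers the base. The fallback sets out from 6 and uses acid-catalysed transesterification (TsOH·H2O 0.2 equiv, MeOH, 50 °C). Here the pyrone is only reversibly protonated and no nucleophilic alkoxide is present. It comes back to the route at 7 and makes no new compound.

**Further compounds**

F1 | step 4 | 6'-hydroxy-2',3',4'-trimethoxyacetophenone (purchased, not made) | CC(=O)c1c(O)cc(OC)c(OC)c1OC
F2 | step 4 | 1-(6-hydroxy-2,3,4-trimethoxyphenyl)-3-(3-acetoxy-4,5-dimethoxyphenyl)propane-1,3-dione | COc1cc(O)c(C(=O)CC(=O)c2cc(OC)c(OC)c(OC(C)=O)c2)c(OC)c1OC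
F3 | step 3 | methyl 3-hydroxy-4,5-dimethoxybenzoate | COC(=O)c1cc(O)c(OC)c(OC)c1
F4 | step 3 | 1-(2,3,4-trimethoxyphenyl)-3-(3-hydroxy-4,5-dimethoxyphenyl)propane-1,3-dione | COc1ccc(C(=O)CC(=O)c2cc(OC)c(OC)c(O)c2)c(OC)c1OC
F0 | step 5 | none | none
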